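Numbering (daucane): ring A is the cyclopentane C1–C2–C3–C4–C5 (C1 quaternary with methyl, C4 carbinol with isopropyl, C5 fusion CH); ring B is the cycloheptene C1–C10=C9–C8–C7–C6–C5.
Enabling feature: in ring B the oxygen-bearing C8 lies between C7 and C9; C7 is bonded to the carbinol carbon C6 (β-hydroxy ketone relation to a C8 carbonyl) and C9 is doubly bonded to C10 on the quaternary C1 (enone relation), so C7–C8–C9 is an acetone 1,3-dianion unit spanning two formyl carbons (C6, C10) held trans on the neighbouring ring A carbons C5 and C1.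
Disconnections, last to first: silyl ethers on the phenol and on C4–O; C8–CH3 (1,2-addition to a C8 enone); C6–O acyl; then ring B by C6–C7 (γ-aldol) plus C9=C10 (intramolecular Horner–Wadsworth–Emmons) from a trans-1,2-diformylcyclopentane and the dianion of dimethyl (2-oxopropyl)phosphonate in one flask.
The dialdehyde is traced to 3-ethoxycyclopent-2-en-1-one: alkenyl Grignard addition with transposition, copper-catalysed asymmetric methyl 1,4-addition with formaldehyde trapping (C1, C5), isopropylcerium addition (C4), then Swern oxidation and ozonolysis (formyl groups at C6 and C10).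
Ring order: ring A is bought as the cyclopentenone; ring B is closed in the key step.

Key step: step 7

Remark: of the two formyl groups of the dialdehyde, the one on the tertiary carbon C5 is taken to be attacked first (the other is neopentyl); the chiral NHC ligand of step 2 is used as the enantiomer that gives 3R.

Step 1
Reactants: 1 3-ethoxycyclopent-2-en-1-one; 2 (2-methylprop-1-en-1-yl)magnesium bromide
Product: 4 3-(2-methylprop-1-en-1-yl)cyclopent-2-en-1-one, via magnesium alkoxide 3 (not isolated)
Conditions: THF, 0 to 25 °C; then 1 M HCl (aq), 25 °C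
Reagents that add atoms: water, O
Why: 1,2-addition of the alkenyl Grignard reagent to the vinylogous ester, then acid-mediated hydrolysis and allylic transposition of the adduct, should give the 3-alkenyl enone (Stork–Danheiser sequence); no stereocentre is formed.

Step 2
Reactants: 4 3-(2-methylprop-1-en-1-yl)cyclopent-2-en-1-one
Product: 6 (2S,3R)-2-(hydroxymethyl)-3-methyl-3-(2-methylprop-1-en-1-yl)cyclopentan-1-one, via magnesium enolate 5 (not isolated)
Conditions: MeMgBr, Cu(OTf)2 (3 mol %), chiral imidazolinium NHC precursor (4 mol %), Et2O, −30 °C; then CH2O (monomer in THF), −78 °C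
Reagents that add atoms: methylmagnesium bromide, C[Mg]Br; formaldehyde, C=O
Why: copper-catalysed asymmetric conjugate addition of the Grignard reagent should be 1,4-selective because the δ-carbon of the dienone is fully substituted, and it sets the quaternary C1 (R) under ligand control; the regiodefined magnesium enolate is then trapped by formaldehyde in an aldol addition anti to the larger 2-methylpropenyl group, which puts the hydroxymethyl group cis to the methyl group (C5, S).

Step 3
Reactants: 6 (2S,3R)-2-(hydroxymethyl)-3-methyl-3-(2-methylprop-1-en-1-yl)cyclopentan-1-one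
Product: 7 (1R,2S,3R)-2-(hydroxymethyl)-3-methyl-3-(2-methylprop-1-en-1-yl)-1-(propan-2-yl)cyclopentan-1-ol
Conditions: CeCl3, i-PrMgCl (excess), THF, −78 to −40 °C
Reagents that add atoms: isopropylmagnesium chloride, CC(C)[Mg]Cl, transferred as isopropylcerium dichloride, CC(C)[Ce](Cl)Cl
Why: the weakly basic organocerium reagent suppresses enolisation and reduction and should add to the ketone from the face opposite the adjacent C5 hydroxymethyl group and the pseudo-axial C1 methyl group, so the new tertiary hydroxyl (C4, R) is cis to the hydroxymethyl group (organocerium 1,2-addition).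

Step 4
Reactants: 7 (1R,2S,3R)-2-(hydroxymethyl)-3-methyl-3-(2-methylprop-1-en-1-yl)-1-(propan-2-yl)cyclopentan-1-ol
Product: 8 triethyl{[(1R,2S,3R)-3-methyl-3-(2-methylprop-1-en-1-yl)-1-(propan-2-yl)-2-{[(triethylsilyl)oxy]methyl}cyclopentyl]oxy}silane
Conditions: Et3SiOTf, 2,6-lutidine, CH2Cl2, −78 to 0 °C
Reagents that add atoms: triethylsilyl trifluoromethanesulfonate, CC[Si](CC)(CC)OS(=O)(=O)C(F)(F)F
Why: a silyl triflate with a hindered pyridine base should silylate both the primary and the hindered tertiary hydroxyl group (bis-silylation); no stereocentre is touched.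

Step 5
Reactants: 8 triethyl{[(1R,2S,3R)-3-methyl-3-(2-methylprop-1-en-1-yl)-1-(propan-2-yl)-2-{[(triethylsilyl)oxy]methyl}cyclopentyl]oxy}silane
Product: 10 (1R,2R,5R)-2-methyl-2-(2-methylprop-1-en-1-yl)-5-(propan-2-yl)-5-[(triethylsilyl)oxy]cyclopentane-1-carbaldehyde, via alkoxysulfonium chloride 9 (not isolated)
Conditions: (COCl)2, DMSO, CH2Cl2, −78 to −40 °C; then Et3N, −78 to 0 °C
Reagents that add atoms: none
Why: under Swern conditions a primary triethylsilyl ether is cleaved by the chlorosulfonium reagent and oxidised directly to the aldehyde while the tertiary silyl ether is inert (Swern oxidation of a primary silyl ether); C5 should keep its configuration because the hindered aldehyde is not enolised by Et3N at low temperature and already has the more stable trans arrangement.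

Step 6
Reactants: 10 (1R,2R,5R)-2-methyl-2-(2-methylprop-1-en-1-yl)-5-(propan-2-yl)-5-[(triethylsilyl)oxy]cyclopentane-1-carbaldehyde
Product: 12 (1S,2R,3R)-1-methyl-3-(propan-2-yl)-3-[(triethylsilyl)oxy]cyclopentane-1,2-dicarbaldehyde, via ozonide 11 (not isolated)
Conditions: O3, CH2Cl2, −78 °C; then PPh3, −78 to 25 °C
Reagents that add atoms: ozone, [O-][O+]=O
Why: ozonolysis with reductive work-up should cleave the electron-rich trisubstituted alkene to the neopentyl aldehyde and acetone, while the existing formyl group and the silyl ether are inert to ozone at −78 °C; no stereocentre is touched.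

Step 7
Reactants: 12 (1S,2R,3R)-1-methyl-3-(propan-2-yl)-3-[(triethylsilyl)oxy]cyclopentane-1,2-dicarbaldehyde; 13 dimethyl (2-oxopropyl)phosphonate
Product: 16 (3R,3aS,4S,8aR)-4-hydroxy-8a-methyl-3-(propan-2-yl)-3-[(triethylsilyl)oxy]-2,3,3a,4,5,8a-hexahydroazulen-6(1H)-one, via phosphonate dianion 14 (not isolated), via aldol adduct 15 (not isolated)
Conditions: 13, NaH, THF, 0 °C; n-BuLi, 0 °C; add slowly to 12, THF, −78 °C; then −78 to 25 °C
Reagents that add atoms: none
Why: Proposed new method: dianion 14 should add through its more reactive γ-carbon (C7) to the C6 formyl group of 12 to give alkoxide 15, whose remaining phosphonate-stabilised carbanion (C9) then attacks the C10 formyl group and collapses with loss of dimethyl phosphate, so that C6–C7 and C9=C10 are formed in one flask. The closest known reactions are the γ-selective aldol addition of β-ketophosphonate 1,3-dianions to aldehydes and the intramolecular Horner–Wadsworth–Emmons closure of cycloheptenones, which are here run in tandem on a 1,4-dialdehyde. Ring B closes by 7-exo-trig attack of C9 on the C10 carbonyl carbon, and the ring allows only the cis alkene. The C6 stereocentre is set by substrate control of the Felkin–Anh type: the nucleophile passes the small C5–H on the flank of the C4 oxygen, away from the C1 flank whose methyl group is cis to the formyl group, which should give the 6S alcohol with its oxygen on the face of C5–H. The step needs site selectivity between the two formyl groups, and this is secured because the C6 formyl group sits on a tertiary carbon with an α-hydrogen whereas the C10 formyl group is neopentyl and every trajectory to it crosses a carbon substituent of C1. C5 should keep its configuration because addition at −78 °C is faster than enolisation and the trans arrangement is also the more stable one.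

Step 8
Reactants: 16 (3R,3aS,4S,8aR)-4-hydroxy-8a-methyl-3-(propan-2-yl)-3-[(triethylsilyl)oxy]-2,3,3a,4,5,8a-hexahydroazulen-6(1H)-one; 17 4-[(tert-butyldimethylsilyl)oxy]benzoic acid
Product: 18 (3R,3aS,4S,8aR)-8a-methyl-6-oxo-3-(propan-2-yl)-3-[(triethylsilyl)oxy]-1,2,3,3a,4,5,6,8a-octahydroazulen-4-yl 4-[(tert-butyldimethylsilyl)oxy]benzoate
Conditions: 17, DCC, DMAP (cat.), CH2Cl2, 0 °C
Reagents that add atoms: none
Why: Steglich esterification (carbodiimide activation with catalytic DMAP) should acylate the only free, secondary hydroxyl group with retention at C6, and the low temperature and catalytic amount of base limit β-elimination of the β-acyloxy ketone.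

Step 9
Reactants: 18 (3R,3aS,4S,8aR)-8a-methyl-6-oxo-3-(propan-2-yl)-3-[(triethylsilyl)oxy]-1,2,3,3a,4,5,6,8a-octahydroazulen-4-yl 4-[(tert-butyldimethylsilyl)oxy]benzoate
Product: 19 (3R,3aS,4S,6R,8aR)-6-hydroxy-6,8a-dimethyl-3-(propan-2-yl)-3-[(triethylsilyl)oxy]-1,2,3,3a,4,5,6,8a-octahydroazulen-4-yl 4-[(tert-butyldimethylsilyl)oxy]benzoate
Conditions: MeLi, CeCl3, THF, −78 °C
Reagents that add atoms: methyllithium, C[Li], transferred as methylcerium dichloride, C[Ce](Cl)Cl
Why: organocerium 1,2-addition to the enone carbonyl is chemoselective over the electron-rich aryl ester and should occur by torsionally preferred pseudo-axial attack on the ring face opposite the pseudo-equatorial C6 aroyloxy group, which leaves the new tertiary hydroxyl cis to the C6 oxygen (C8, R).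

Step 10
Reactants: 19 (3R,3aS,4S,6R,8aR)-6-hydroxy-6,8a-dimethyl-3-(propan-2-yl)-3-[(triethylsilyl)oxy]-1,2,3,3a,4,5,6,8a-octahydroazulen-4-yl 4-[(tert-butyldimethylsilyl)oxy]benzoate
Product: 20 (3R,3aS,4S,6R,8aR)-3,6-dihydroxy-6,8a-dimethyl-3-(propan-2-yl)-1,2,3,3a,4,5,6,8a-octahydroazulen-4-yl 4-hydroxybenzoate
Conditions: Bu4NF, AcOH, THF, 0 to 25 °C
Reagents that add atoms: none
Why: fluoride should cleave the aryl silyl ether and the tertiary triethylsilyl ether in one operation, and buffering with acetic acid protects the benzoate and the tertiary allylic alcohol (fluoride desilylation); no stereocentre is affected.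

Compound list
1 | 3-ethoxycyclopent-2-en-1-one | CCOC1=CC(=O)CC1 | starting material
2 | (2-methylprop-1-en-1-yl)magnesium bromide | CC(C)=C[Mg]Br | starting material
3 | bromomagnesium 3-ethoxy-1-(2-methylprop-1-en-1-yl)cyclopent-2-en-1-olate (racemic 1,2-adduct) | CCOC1=CC(O[Mg]Br)(C=C(C)C)CC1 | intermediate
4 | 3-(2-methylprop-1-en-1-yl)cyclopent-2-en-1-one | CC(C)=CC1=CC(=O)CC1 | intermediate
5 | bromomagnesium (3R)-3-methyl-3-(2-methylprop-1-en-1-yl)cyclopent-1-en-1-olate | Br[Mg]OC1=C[C@@](C)(C=C(C)C)CC1 | intermediate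
6 | (2S,3R)-2-(hydroxymethyl)-3-methyl-3-(2-methylprop-1-en-1-yl)cyclopentan-1-one | O=C1CC[C@](C)(C=C(C)C)[C@H]1CO | intermediate
7 | (1R,2S,3R)-2-(hydroxymethyl)-3-methyl-3-(2-methylprop-1-en-1-yl)-1-(propan-2-yl)cyclopentan-1-ol | CC(C)[C@]1(O)CC[C@](C)(C=C(C)C)[C@H]1CO | intermediate
8 | triethyl{[(1R,2S,3R)-3-methyl-3-(2-methylprop-1-en-1-yl)-1-(propan-2-yl)-2-{[(triethylsilyl)oxy]methyl}cyclopentyl]oxy}silane | CC(C)[C@]1(O[Si](CC)(CC)CC)CC[C@](C)(C=C(C)C)[C@H]1CO[Si](CC)(CC)CC | intermediate
9 | dimethyl{[(1S,2R,5R)-2-methyl-2-(2-methylprop-1-en-1-yl)-5-(propan-2-yl)-5-[(triethylsilyl)oxy]cyclopentyl]methoxy}sulfonium chloride | CC(C)[C@]1(O[Si](CC)(CC)CC)CC[C@](C)(C=C(C)C)[C@H]1CO[S+](C)C.[Cl-] | intermediate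
10 | (1R,2R,5R)-2-methyl-2-(2-methylprop-1-en-1-yl)-5-(propan-2-yl)-5-[(triethylsilyl)oxy]cyclopentane-1-carbaldehyde | CC(C)[C@]1(O[Si](CC)(CC)CC)CC[C@](C)(C=C(C)C)[C@H]1C=O | intermediate
11 | (1R,2S,5R)-2-(5,5-dimethyl-1,2,4-trioxolan-3-yl)-2-methyl-5-(propan-2-yl)-5-[(triethylsilyl)oxy]cyclopentane-1-carbaldehyde (both configurations at the trioxolane carbon) | CC(C)[C@]1(O[Si](CC)(CC)CC)CC[C@](C)(C2OOC(C)(C)O2)[C@H]1C=O | intermediate
12 | (1S,2R,3R)-1-methyl-3-(propan-2-yl)-3-[(triethylsilyl)oxy]cyclopentane-1,2-dicarbaldehyde (formyl groups trans) | CC(C)[C@]1(O[Si](CC)(CC)CC)CC[C@](C)(C=O)[C@H]1C=O | intermediate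
13 | dimethyl (2-oxopropyl)phosphonate | COP(=O)(OC)CC(C)=O | starting material
14 | sodium lithium salt of the 1,3-dianion of dimethyl (2-oxopropyl)phosphonate | [Na+].[Li+].[CH2-]C(=O)[CH-]P(=O)(OC)OC | intermediate
15 | dimethyl [(4S)-4-{(1S,2S,5R)-2-formyl-2-methyl-5-(propan-2-yl)-5-[(triethylsilyl)oxy]cyclopentyl}-4-hydroxy-2-oxobutyl]phosphonate (present in the flask as its alkoxide and phosphonate anion; drawn neutral) | CC(C)[C@]1(O[Si](CC)(CC)CC)CC[C@](C)(C=O)[C@H]1[C@@H](O)CC(=O)CP(=O)(OC)OC | intermediate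
16 | (3R,3aS,4S,8aR)-4-hydroxy-8a-methyl-3-(propan-2-yl)-3-[(triethylsilyl)oxy]-2,3,3a,4,5,8a-hexahydroazulen-6(1H)-one | CC(C)[C@]1(O[Si](CC)(CC)CC)CC[C@]2(C)C=CC(=O)C[C@H](O)[C@H]21 | intermediate
17 | 4-[(tert-butyldimethylsilyl)oxy]benzoic acid | CC(C)(C)[Si](C)(C)Oc1ccc(cc1)C(O)=O | starting material
18 | (3R,3aS,4S,8aR)-8a-methyl-6-oxo-3-(propan-2-yl)-3-[(triethylsilyl)oxy]-1,2,3,3a,4,5,6,8a-octahydroazulen-4-yl 4-[(tert-butyldimethylsilyl)oxy]benzoate | CC(C)[C@]1(O[Si](CC)(CC)CC)CC[C@]2(C)C=CC(=O)C[C@H](OC(=O)c3ccc(O[Si](C)(C)C(C)(C)C)cc3)[C@H]21 | intermediate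
19 | (3R,3aS,4S,6R,8aR)-6-hydroxy-6,8a-dimethyl-3-(propan-2-yl)-3-[(triethylsilyl)oxy]-1,2,3,3a,4,5,6,8a-octahydroazulen-4-yl 4-[(tert-butyldimethylsilyl)oxy]benzoate | CC(C)[C@]1(O[Si](CC)(CC)CC)CC[C@]2(C)C=C[C@](C)(O)C[C@H](OC(=O)c3ccc(O[Si](C)(C)C(C)(C)C)cc3)[C@H]21 | intermediate
20 | (3R,3aS,4S,6R,8aR)-3,6-dihydroxy-6,8a-dimethyl-3-(propan-2-yl)-1,2,3,3a,4,5,6,8a-octahydroazulen-4-yl 4-hydroxybenzoate | CC(C)[C@]1(O)CC[C@]2(C)C=C[C@](C)(O)C[C@H](OC(=O)c3ccc(O)cc3)[C@H]21 | target

Total step count: 10. Longest linear sequence: 10 steps (1 to 20; 2, 13 and 17 are purchased).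

Steps most likely to fail

Step 7 (proposed tandem annulation). The first addition may go to the wrong formyl group (C10 instead of C6), the facial selectivity at C6 may be poor, or the ring-closing olefination may stall on the neopentyl aldehyde. The fallback uses known reactions in separate stages and sets out from aldehyde 10, which has only the C6 formyl group. Addition of dianion 14 (THF, −78 °C) should give dimethyl [(4S)-4-hydroxy-4-{(1S,2R,5R)-2-methyl-2-(2-methylprop-1-en-1-yl)-5-(propan-2-yl)-5-[(triethylsilyl)oxy]cyclopentyl}-2-oxobutyl]phosphonate F1, whose C6 epimers can be separated at this acyclic stage. Ozonolysis (O3, CH2Cl2, −78 °C; then PPh3) then frees the C10 formyl group and gives compound 15, this time isolated in its neutral form. LiCl and DBU in MeCN at 25 °C should close ring B by intramolecular Horner–Wadsworth–Emmons olefination, and the route is rejoined at 16.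

Step 9. The methyl addition to the C8 carbonyl may show poor facial selectivity (attack from the face of the C6 ester). The fallback sets out from 16 and lets the free C6 hydroxyl direct the oxygen to C8. Methylenation with Ph3P=CH2 (THF, 0 °C) should give (3R,3aS,4S,8aR)-8a-methyl-6-methylidene-3-(propan-2-yl)-3-[(triethylsilyl)oxy]-1,2,3,3a,4,5,6,8a-octahydroazulen-4-ol F2. Homoallylic-hydroxyl-directed epoxidation of the exocyclic alkene (VO(acac)2, t-BuOOH, CH2Cl2, 0 °C) should deliver oxygen syn to the C6 hydroxyl and give (3R,3aS,4S,6R,8aR)-8a-methyl-3-(propan-2-yl)-3-[(triethylsilyl)oxy]-2,3,3a,4,5,8a-hexahydro-1H-spiro[azulene-6,2'-oxiran]-4-ol F3. LiEt3BH (THF, 0 °C) should open the epoxide at its CH2 carbon to (3R,3aS,4S,6R,8aR)-6,8a-dimethyl-3-(propan-2-yl)-3-[(triethylsilyl)oxy]-1,2,3,3a,4,5,6,8a-octahydroazulene-4,6-diol F4. Acylation of the secondary hydroxyl alone with 17 (DCC, DMAP, CH2Cl2, 0 °C) rejoins the route at 19.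

Step 2. The enantioselectivity of the methyl transfer may be insufficient, or 1,6-addition to the dienone may compete. The fallback forms the other bond at the quaternary carbon and sets out from Grignard reagent 2. Transmetalation with Me2AlCl (Et2O, −30 °C) should give dimethyl(2-methylprop-1-en-1-yl)aluminium F5. Copper-catalysed asymmetric conjugate addition of its alkenyl group to purchased 3-methylcyclopent-2-en-1-one (Cu(OTf)2, chiral NHC ligand, Et2O, −30 °C) should give dimethylaluminium (3R)-3-methyl-3-(2-methylprop-1-en-1-yl)cyclopent-1-en-1-olate F6. Activation with MeLi and trapping with monomeric formaldehyde (−78 °C) rejoins the route at 6.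

Further compounds
F1 | step 7 | dimethyl [(4S)-4-hydroxy-4-{(1S,2R,5R)-2-methyl-2-(2-methylprop-1-en-1-yl)-5-(propan-2-yl)-5-[(triethylsilyl)oxy]cyclopentyl}-2-oxobutyl]phosphonate | CC(C)[C@]1(O[Si](CC)(CC)CC)CC[C@](C)(C=C(C)C)[C@H]1[C@@H](O)CC(=O)CP(=O)(OC)OC
F2 | step 9 | (3R,3aS,4S,8aR)-8a-methyl-6-methylidene-3-(propan-2-yl)-3-[(triethylsilyl)oxy]-1,2,3,3a,4,5,6,8a-octahydroazulen-4-ol | CC(C)[C@]1(O[Si](CC)(CC)CC)CC[C@]2(C)C=CC(=C)C[C@H](O)[C@H]21
F3 | step 9 | (3R,3aS,4S,6R,8aR)-8a-methyl-3-(propan-2-yl)-3-[(triethylsilyl)oxy]-2,3,3a,4,5,8a-hexahydro-1H-spiro[azulene-6,2'-oxiran]-4-ol | CC(C)[C@]1(O[Si](CC)(CC)CC)CC[C@]2(C)C=C[C@]3(OC3)C[C@H](O)[C@H]21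
F4 | step 9 | (3R,3aS,4S,6R,8aR)-6,8a-dimethyl-3-(propan-2-yl)-3-[(triethylsilyl)oxy]-1,2,3,3a,4,5,6,8a-octahydroazulene-4,6-diol | CC(C)[C@]1(O[Si](CC)(CC)CC)CC[C@]2(C)C=C[C@](C)(O)C[C@H](O)[C@H]21
F5 | step 2 | dimethyl(2-methylprop-1-en-1-yl)aluminium | CC(C)=C[Al](C)C
F6 | step 2 | dimethylaluminium (3R)-3-methyl-3-(2-methylprop-1-en-1-yl)cyclopent-1-en-1-olate | C[Al](C)OC1=C[C@@](C)(C=C(C)C)CC1
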